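**Plan**

- Retrosynthesis: the Z-alkene C4=C5 of the 1,3-diene is read as an alkyne (cis-semireduction last). The bond from the carbinol carbon C7 to the allylic CH2 (C6) is then cut, giving a thiazole aldehyde (16 heavy atoms) and an allenyl pinacol boronate carrying the whole methylidene–carbamate chain (12 heavy atoms plus boron).
- Enabling feature: C7 lies between the quaternary CMe2 carbon on thiazole C2 (so the aldehyde cannot enolise) and a CH2 next to the Z-CH=CH of the diene. As its alkyne this is a CH(OH)–CH2–C≡C array, the direct product of an allenylboron SE2' addition; the methylidene carbon on the boron-bearing carbon cannot compete, since it would have to give a cumulene.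
- Thiazole half: Hantzsch ring synthesis, then the (2Z)-hexa-2,5-dienyl chain at C4 by ester half-reduction and Wittig reaction, then the neopentyl ester is taken to the aldehyde.
- Carbamate half: but-3-yn-1-amine to the carbamate, 2-iodoalkene, Sonogashira coupling with propargyl alcohol, carbonate, and copper-catalysed SN2' borylation to the allenyl boronate.
- Union by allenylboration under chiral phosphoric acid catalysis, then Zn(Cu/Ag) cis-reduction of the conjugated enyne.
- Stereochemistry: C7 (R) from the catalyst in the union; the side-chain Z-alkene from the salt-free Wittig reaction; the C4=C5 Z-alkene from the cis-reduction.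

Key step: step 11

Remark: the (R) antipode of the phosphoric acid is assigned to Re-face attack on the aldehyde (which gives the R carbinol) by analogy with the accepted transition-state model for this catalyst family; the antipodal acid is equally available should the sense prove reversed.

**Route**

Step 1
Reactants: 1 ethyl 2-cyano-2-methylpropanoate
Product: 2 ethyl 3-amino-2,2-dimethyl-3-sulfanylidenepropanoate (primary thioamide)
Conditions: (EtO)2P(S)SH (1.5 equiv), H2O (2 equiv), 1,2-dimethoxyethane, 70 °C
Reagents that add atoms: O,O-diethyl dithiophosphate, CCOP(=S)(S)OCC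
Why: Thiolysis of a nitrile to a primary thioamide by a dithiophosphoric acid; the α-ester activates the nitrile and the hindered ester should survive.

Step 2
Reactants: 2 ethyl 3-amino-2,2-dimethyl-3-sulfanylidenepropanoate; 3 ethyl 4-chloro-3-oxobutanoate
Product: 4 ethyl 2-[4-(2-ethoxy-2-oxoethyl)-1,3-thiazol-2-yl]-2-methylpropanoate
Conditions: EtOH, 70 °C; aqueous NaHCO3 work-up
Reagents that add atoms: none
Why: Hantzsch thiazole synthesis (S-alkylation at CH2Cl, N-attack on the ketone, dehydration), which places CH2CO2Et at C4 and the CMe2CO2Et group at C2.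

Step 3
Reactants: 4 ethyl 2-[4-(2-ethoxy-2-oxoethyl)-1,3-thiazol-2-yl]-2-methylpropanoate; 5 (but-3-en-1-yl)triphenylphosphonium bromide
Product: 7 ethyl 2-{4-[(2Z)-hexa-2,5-dien-1-yl]-1,3-thiazol-2-yl}-2-methylpropanoate, via thiazolylacetaldehyde 6 (not isolated)
Conditions: DIBAL-H (i-Bu2AlH, 1.05 equiv), CH2Cl2, -78 °C; MeOH quench, cold aqueous KNaC4H4O6 work-up; crude 6 in THF added at -78 °C to the ylide made from 5 and NaN(SiMe3)2 in THF, then to 0 °C
Reagents that add atoms: none
Why: At -78 °C the hydride should go to the unhindered heteroarylacetic ester and not to the ester on the quaternary carbon, and the salt-free non-stabilised ylide should then give the Z-alkene under kinetic control (Wittig reaction).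

Step 4
Reactants: 7 ethyl 2-{4-[(2Z)-hexa-2,5-dien-1-yl]-1,3-thiazol-2-yl}-2-methylpropanoate
Product: 8 2-{4-[(2Z)-hexa-2,5-dien-1-yl]-1,3-thiazol-2-yl}-2-methylpropan-1-ol
Conditions: LiAlH4, THF, 0 °C
Reagents that add atoms: none
Why: Hydride reduction of the remaining neopentyl ester to the primary alcohol; the skipped diene and the thiazole are inert to LiAlH4.

Step 5
Reactants: 8 2-{4-[(2Z)-hexa-2,5-dien-1-yl]-1,3-thiazol-2-yl}-2-methylpropan-1-ol
Product: 9 2-{4-[(2Z)-hexa-2,5-dien-1-yl]-1,3-thiazol-2-yl}-2-methylpropanal
Conditions: Dess–Martin periodinane, CH2Cl2, 0 °C to room temperature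
Reagents that add atoms: none
Why: Dess–Martin oxidation of a primary alcohol under non-basic conditions; the aldehyde has no α-hydrogen and the skipped diene should not migrate.

Step 6
Reactants: 10 but-3-yn-1-amine
Product: 11 methyl N-(but-3-yn-1-yl)carbamate
Conditions: ClCO2Me, Et3N, CH2Cl2, 0 °C
Reagents that add atoms: methyl chloroformate, COC(=O)Cl
Why: Acylation of the primary amine by the chloroformate (carbamate formation).

Step 7
Reactants: 11 methyl N-(but-3-yn-1-yl)carbamate
Product: 12 methyl N-(3-iodobut-3-en-1-yl)carbamate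
Conditions: NaI, Me3SiCl, H2O (0.5 equiv per NaI), MeCN, room temperature
Reagents that add atoms: sodium iodide, [Na+].[I-]
Why: Markovnikov hydroiodination of the terminal alkyne by HI generated in the flask should give the 2-iodo-1-alkene; the carbamate is stable at room temperature.

Step 8
Reactants: 12 methyl N-(3-iodobut-3-en-1-yl)carbamate; 13 prop-2-yn-1-ol
Product: 14 methyl N-(6-hydroxy-3-methylidenehex-4-yn-1-yl)carbamate
Conditions: Pd(PPh3)2Cl2 (2 mol%), CuI (4 mol%), Et3N, THF, room temperature
Reagents that add atoms: none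
Why: Sonogashira coupling (oxidative addition of the alkenyl iodide to zerovalent palladium, transmetalation from the copper acetylide, reductive elimination) builds the cross-conjugated enyne.

Step 9
Reactants: 14 methyl N-(6-hydroxy-3-methylidenehex-4-yn-1-yl)carbamate
Product: 15 methyl N-{6-[(methoxycarbonyl)oxy]-3-methylidenehex-4-yn-1-yl}carbamate
Conditions: ClCO2Me, pyridine, CH2Cl2, 0 °C
Reagents that add atoms: methyl chloroformate, COC(=O)Cl
Why: O-acylation of the propargylic alcohol to the carbonate, the leaving group for the borylation; the carbamate N–H should not be acylated under these conditions.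

Step 10
Reactants: 15 methyl N-{6-[(methoxycarbonyl)oxy]-3-methylidenehex-4-yn-1-yl}carbamate
Product: 16 methyl N-[3-methylidene-4-(4,4,5,5-tetramethyl-1,3,2-dioxaborolan-2-yl)hexa-4,5-dien-1-yl]carbamate
Conditions: B2pin2 (1.3 equiv), CuCl (10 mol%), Xantphos (10 mol%), KOC(CH3)3 (10 mol%), THF, room temperature
Reagents that add atoms: bis(pinacolato)diboron, CC1(C)OB(B2OC(C)(C)C(C)(C)O2)OC1(C)C
Why: Copper-catalysed γ-selective SN2' borylation of a propargylic carbonate: the boryl copper species adds across the alkyne with boron on the carbon remote from the carbonate, and β-elimination of the carbonate (which loses CO2) releases the 1,1-disubstituted allenyl boronate.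

Step 11
Reactants: 9 2-{4-[(2Z)-hexa-2,5-dien-1-yl]-1,3-thiazol-2-yl}-2-methylpropanal; 16 methyl N-[3-methylidene-4-(4,4,5,5-tetramethyl-1,3,2-dioxaborolan-2-yl)hexa-4,5-dien-1-yl]carbamate
Product: 18 methyl N-[(7R)-8-{4-[(2Z)-hexa-2,5-dien-1-yl]-1,3-thiazol-2-yl}-7-hydroxy-8-methyl-3-methylidenenon-4-yn-1-yl]carbamate, via pinacol borate ester 17 (not isolated)
Conditions: 16 (1.5 equiv), (R)-3,3'-bis(2,4,6-triisopropylphenyl)-1,1'-binaphthyl-2,2'-diyl hydrogen phosphate ((R)-TRIP, 10 mol%), 4 Å molecular sieves, toluene, 0 °C to room temperature; aqueous NaHCO3 work-up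
Reagents that add atoms: none
Why: The phosphoric acid hydrogen-bonds through P–OH to a pinacol oxygen of 16 and through P=O to the formyl hydrogen of 9, the aldehyde oxygen binds boron, and the CH2 terminus of the allene attacks the carbonyl carbon in a six-membered chair-like SE2' transition state in which the C–B bond becomes the alkyne π bond, giving borate 17, which is hydrolysed on work-up. The closest known reaction type is the chiral-phosphoric-acid-catalysed allenylboration (propargylation) of aldehydes with allenyl pinacol boronates. No ring is closed. The single new stereocenter C7 is controlled by the catalyst, whose 2,4,6-triisopropylphenyl walls should leave the Re face of the bound aldehyde open and so give the R carbinol. The step needs SE2' regioselectivity (homopropargylic, not allenic, alcohol), secured because boron sits on an sp2 carbon whose only cyclic pathway runs through the allene terminus, and chemoselectivity for the aldehyde, which is the only electrophile and, being α-quaternary, can neither enolise nor epimerise. The uncatalysed addition of pinacol allenylboronates is slow at this temperature, so the catalysed path should carry the reaction.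

Step 12
Reactants: 18 methyl N-[(7R)-8-{4-[(2Z)-hexa-2,5-dien-1-yl]-1,3-thiazol-2-yl}-7-hydroxy-8-methyl-3-methylidenenon-4-yn-1-yl]carbamate
Product: 19 mycothiazole, methyl N-[(4Z,7R)-8-{4-[(2Z)-hexa-2,5-dien-1-yl]-1,3-thiazol-2-yl}-7-hydroxy-8-methyl-3-methylidenenon-4-en-1-yl]carbamate
Conditions: Zn dust activated with Cu(OAc)2 and AgNO3, MeOH/H2O (1:1), room temperature to 40 °C
Reagents that add atoms: none
Why: Activated zinc transfers two hydrogens cis to the alkyne that is activated by conjugation with the methylidene group (Boland reduction), which should set the Z-diene without over-reduction and without touching the isolated alkenes, the thiazole or the carbamate.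

**Compound list**

1 | ethyl 2-cyano-2-methylpropanoate | CCOC(=O)C(C)(C)C#N | starting material
2 | ethyl 3-amino-2,2-dimethyl-3-sulfanylidenepropanoate | CCOC(=O)C(C)(C)C(N)=S | intermediate
3 | ethyl 4-chloro-3-oxobutanoate | CCOC(=O)CC(=O)CCl | starting material
4 | ethyl 2-[4-(2-ethoxy-2-oxoethyl)-1,3-thiazol-2-yl]-2-methylpropanoate | CCOC(=O)Cc1csc(C(C)(C)C(=O)OCC)n1 | intermediate
5 | (but-3-en-1-yl)triphenylphosphonium bromide | C=CCC[P+](c1ccccc1)(c1ccccc1)c1ccccc1.[Br-] | starting material
6 | ethyl 2-methyl-2-[4-(2-oxoethyl)-1,3-thiazol-2-yl]propanoate | CCOC(=O)C(C)(C)c1nc(CC=O)cs1 | intermediate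
7 | ethyl 2-{4-[(2Z)-hexa-2,5-dien-1-yl]-1,3-thiazol-2-yl}-2-methylpropanoate | C=CC/C=C\Cc1csc(C(C)(C)C(=O)OCC)n1 | intermediate
8 | 2-{4-[(2Z)-hexa-2,5-dien-1-yl]-1,3-thiazol-2-yl}-2-methylpropan-1-ol | C=CC/C=C\Cc1csc(C(C)(C)CO)n1 | intermediate
9 | 2-{4-[(2Z)-hexa-2,5-dien-1-yl]-1,3-thiazol-2-yl}-2-methylpropanal | C=CC/C=C\Cc1csc(C(C)(C)C=O)n1 | intermediate
10 | but-3-yn-1-amine | C#CCCN | starting material
11 | methyl N-(but-3-yn-1-yl)carbamate | C#CCCNC(=O)OC | intermediate
12 | methyl N-(3-iodobut-3-en-1-yl)carbamate | C=C(I)CCNC(=O)OC | intermediate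
13 | prop-2-yn-1-ol | C#CCO | starting material
14 | methyl N-(6-hydroxy-3-methylidenehex-4-yn-1-yl)carbamate | C=C(C#CCO)CCNC(=O)OC | intermediate
15 | methyl N-{6-[(methoxycarbonyl)oxy]-3-methylidenehex-4-yn-1-yl}carbamate | C=C(C#CCOC(=O)OC)CCNC(=O)OC | intermediate
16 | methyl N-[3-methylidene-4-(4,4,5,5-tetramethyl-1,3,2-dioxaborolan-2-yl)hexa-4,5-dien-1-yl]carbamate | C=C=C(B1OC(C)(C)C(C)(C)O1)C(=C)CCNC(=O)OC | intermediate
17 | methyl N-[(7R)-8-{4-[(2Z)-hexa-2,5-dien-1-yl]-1,3-thiazol-2-yl}-8-methyl-3-methylidene-7-[(4,4,5,5-tetramethyl-1,3,2-dioxaborolan-2-yl)oxy]non-4-yn-1-yl]carbamate | C=CC/C=C\Cc1csc(C(C)(C)[C@H](OB2OC(C)(C)C(C)(C)O2)CC#CC(=C)CCNC(=O)OC)n1 | intermediate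
18 | methyl N-[(7R)-8-{4-[(2Z)-hexa-2,5-dien-1-yl]-1,3-thiazol-2-yl}-7-hydroxy-8-methyl-3-methylidenenon-4-yn-1-yl]carbamate | C=CC/C=C\Cc1csc(C(C)(C)[C@H](O)CC#CC(=C)CCNC(=O)OC)n1 | intermediate
19 | mycothiazole, methyl N-[(4Z,7R)-8-{4-[(2Z)-hexa-2,5-dien-1-yl]-1,3-thiazol-2-yl}-7-hydroxy-8-methyl-3-methylidenenon-4-en-1-yl]carbamate | C=CC/C=C\Cc1csc(C(C)(C)[C@H](O)C/C=C\C(=C)CCNC(=O)OC)n1 | target

**Step count and risks**

Total steps: 12 (steps 1 to 5 for the thiazole aldehyde, steps 6 to 10 for the allenyl boronate, steps 11 and 12 after the union).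
Longest linear sequence: 7 steps (1 to 5, 11, 12; the branch 6 to 10, 11, 12 is equally long).

Steps most likely to fail:

1. Step 11. Facial discrimination may be poor or turnover may stall, because the basic thiazole nitrogen can bind the phosphoric acid and the neopentyl aldehyde adds slowly, which lets the unselective background path compete. Fallback: setting out from 9 and 16, the union is run without the acid (toluene, 60 °C), which should give the racemic pinacol borate ester F1 and, after aqueous work-up, the racemic alcohol F2. Dess–Martin oxidation should give the ketone F3. Corey–Bakshi–Shibata reduction ((S)-2-methyl-CBS-oxazaborolidine, catecholborane, toluene, -78 °C), with the CMe2-thiazolyl group as the large and the propargylic CH2 as the small substituent, should return 18, where the route is rejoined. Stereocontrol thus moves from the C–C bond formation to a ketone reduction.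

2. Step 10. The boryl copper species may add to the conjugated enyne instead of displacing the carbonate, and the vinylallene boronate may protodeboronate on silica or dimerise by cycloaddition on concentration. Fallback: setting out from 9, the same phosphoric acid catalysis is applied to commercial allenylboronic acid pinacol ester (4,4,5,5-tetramethyl-2-(propa-1,2-dien-1-yl)-1,3,2-dioxaborolane), which should give the borate ester F4 and, on work-up, the terminal alkyne (3R)-2-{4-[(2Z)-hexa-2,5-dien-1-yl]-1,3-thiazol-2-yl}-2-methylhex-5-yn-3-ol F5. Sonogashira coupling of this alkyne with iodoalkene 12 (Pd(PPh3)2Cl2, CuI, Et3N, THF, room temperature) should give 18, where the route is rejoined. The diene-bearing half is then attached after the carbinol is made, and steps 8 to 10 are not needed.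

3. Step 3. Chemoselectivity between the two esters may be lost or the ester over-reduced, the basic ylide may enolise the heteroarylacetaldehyde with migration of the double bond into conjugation, and the Z-selectivity may erode. Fallback: setting out from 2, Hantzsch condensation with 1,3-dichloroacetone (EtOH, 70 °C) should give the chloromethylthiazole F6. Copper-mediated coupling with pent-1-en-4-yne (CuI, NaI, Cs2CO3, DMF, room temperature) should give the skipped enyne F7. Semihydrogenation over Pd/CaCO3 poisoned with Pb(OAc)2, with quinoline (H2, 1 atm, EtOAc), should give 7, where the route is rejoined. This avoids both the ester differentiation and the enolisable aldehyde.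

**Further compounds**

F1 | step 11 | racemic methyl N-[8-{4-[(2Z)-hexa-2,5-dien-1-yl]-1,3-thiazol-2-yl}-8-methyl-3-methylidene-7-[(4,4,5,5-tetramethyl-1,3,2-dioxaborolan-2-yl)oxy]non-4-yn-1-yl]carbamate | C=CC/C=C\Cc1csc(C(C)(C)C(OB2OC(C)(C)C(C)(C)O2)CC#CC(=C)CCNC(=O)OC)n1
F2 | step 11 | racemic methyl N-[8-{4-[(2Z)-hexa-2,5-dien-1-yl]-1,3-thiazol-2-yl}-7-hydroxy-8-methyl-3-methylidenenon-4-yn-1-yl]carbamate | C=CC/C=C\Cc1csc(C(C)(C)C(O)CC#CC(=C)CCNC(=O)OC)n1
F3 | step 11 | methyl N-[8-{4-[(2Z)-hexa-2,5-dien-1-yl]-1,3-thiazol-2-yl}-8-methyl-3-methylidene-7-oxonon-4-yn-1-yl]carbamate | C=CC/C=C\Cc1csc(C(C)(C)C(=O)CC#CC(=C)CCNC(=O)OC)n1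
F4 | step 10 | 2-{[(3R)-2-{4-[(2Z)-hexa-2,5-dien-1-yl]-1,3-thiazol-2-yl}-2-methylhex-5-yn-3-yl]oxy}-4,4,5,5-tetramethyl-1,3,2-dioxaborolane | C=CC/C=C\Cc1csc(C(C)(C)[C@H](OB2OC(C)(C)C(C)(C)O2)CC#C)n1
F5 | step 10 | (3R)-2-{4-[(2Z)-hexa-2,5-dien-1-yl]-1,3-thiazol-2-yl}-2-methylhex-5-yn-3-ol | C=CC/C=C\Cc1csc(C(C)(C)[C@H](O)CC#C)n1
F6 | step 3 | ethyl 2-[4-(chloromethyl)-1,3-thiazol-2-yl]-2-methylpropanoate | CCOC(=O)C(C)(C)c1nc(CCl)cs1
F7 | step 3 | ethyl 2-[4-(hex-5-en-2-yn-1-yl)-1,3-thiazol-2-yl]-2-methylpropanoate | C=CCC#CCc1csc(C(C)(C)C(=O)OCC)n1
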